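The blue target cannot have stalled for want of coupling partner, since 2.50 equiv were charged and the target reads no higher than 67.3% of the starting material.

all flasks: starting material 10 mM; free catalyst 15 mol%; second catalyst 1 mol%

| run | coupling partner | temperature | remark | time |
|---|---|---|---|---|
| blue | 2.5 equiv | −20 °C | the very flask that is asked about, followed so far |  |
| teal | 2.5 equiv | −25 °C | run made earlier |  |
| flask | 2.50 equiv | −20 °C |  | 8.0 d |

- blue (time / d: target / %): 1.25: 58.3; 2.50: 64.5; 4.00: 67.3; 5.00: 65.4; 6.00: 65.0
- teal (time / d: target / %): 1.25: 49.0; 2.50: 61.0; 4.00: 62.2; 5.00: 61.2; 6.00: 63.3

(each reading ± 1 percentage point)

- Saturday's: at 8.0 d raise the temperature by 15 K, then wait 15 d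
- Sunday's: change nothing and wait 15 d more
- Wednesday's: at 8.0 d add free catalyst, 50.0% of the amount charged, then wait 15 d
- Monday's: at 8.0 d add coupling partner, 50.0% of the amount charged, then wait 15 d

- what is added takes up no volume worth counting
- the analysis behind the earlier runs scatters by 1 percentage point, standard deviation
- a reading or a percentage of target counts all its forms, free or not
- "the catalyst" is free catalyst with its forms; second catalyst is a second catalyst

- target, in percent of the starting material first charged, at 8.0 d
- what to do for the largest gain in target; "none" if nothing gains more than 2 percentage points (Saturday's / Sunday's / Wednesday's / Monday's / none)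
- target present, in percent of the starting material first charged, after Sunday's
- target present, in percent of the starting material first charged, after Wednesday's

Compare two rates at one moment. Suppose target forms from the unconverted rest of the charge with coupling partner, and also falls back. Early on the forward rate wins. As target rises, the rest and the partner shrink, so the forward rate drifts down to the back rate and the readings go flat. This is thermodynamic control, assumed here and not shown by the readings.

Now weigh the numbers before reading any. The readings at 1.25 d may be off without harm, since the questions ask about 8.0 d and later. The answer at 8.0 d takes over any error in the blue plateau height in full. Monday's gain barely feels it: take the highest blue reading as the plateau and the quotient defined below becomes 113 /M, with a gain of 9.7 percentage points. Saturday's is delicate: it stretches the gap between two plateaus, each read from readings scattered by 1 point, to a rise of 15 K.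

Then read the numbers. The flat blue readings average 65.5% and the teal ones 61.9%. 103 /M is the balance quotient, target divided by the rest of the charge and by the coupling partner left, as concentrations. My reckoning: waiting and more free catalyst leave blue at 65.5%, and Monday's gains 10 points, the firmest choice.

The forecast differs: “something dies, most likely the catalyst”. It gives 65.5% now, 65.5% after Sunday's, 78% after Wednesday's, and chooses Wednesday's.

The flask gives 64.9%, 64.9% after Sunday's and 64.9% after Wednesday's, and the best is Monday's, gaining 10 points against the reckoned 10 points from 103 /M.

    crystals ⇌ target, rate k1*(cs1 - [target]) while solid is left; crystals form when [target] > cs1 (solubility = 8.40 mM, k = 2.30 /h)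
    coupling partner + second catalyst + intermediate ⇌ second catalyst + target (K = 100 /M, k = 1.80 × 10⁵ /M²/h, Ea = 36.0 kJ/mol, ΔH = 10.0 kJ/mol)
    starting material + free catalyst → free catalyst + intermediate (k = 54.0 /M/h, Ea = 41.0 kJ/mol)
    (constants at −20 °C)

The coupling step relaxes, both ways together, with a half-life of 0.0501 d, short against the 8.0 d. At 8.00 d the flask holds target 64.9% beside intermediate 35.1%, with free catalyst at 100%. For the same recipe at 4.0 mM of starting material, 103 /M reckons target at 45.7%, and that flask holds 44.9%.

All runs come from a simulation with constants of no real substance; scatter was added.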